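**Plan**

1. Retrosynthesis first removes the protecting groups, then restores a C11 ketone, returns the 8(17)-alkene and 9α-H to a conjugated C8=C9 enone, and returns C5–H to a C5=C6 alkene.
2. Ring B (C5–C10) is then cut at C7–C8 and C9–C10. C8 and C9 each carry one carbon substituent (C17 and the C11–C15 chain) and C10 is quaternary, so C8–C9 is an alkyne (an ynone) and C10=C5–C6=C7 is a 2-vinylcyclohexene built on ring A.
3. The diene is cut at C5–C6 (enol triflate plus vinyl), C10–C20 and C4–C18 (two methylations of a cyclohexanone β-keto ester). The ynone is cut at C9–C11 (Weinreb amide plus propynyl Grignard) back to 3-hydroxy-3-methylglutarate.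
4. Forward: ring A is bought, ring B forms in the [4+2] step with the whole side chain attached, then hydrogenation, photodeconjugation, C11 deoxygenation and deprotection.
5. Stereochemistry: C4 from an auxiliary-controlled methylation, C13 from an esterase desymmetrisation, C10 from cycloaddition anti to the C4 ester, C5 from α-face hydrogenation, C9 from α-face protonation of a dienol.

Key step: step 11

Numbering: labdane numbering is used for all bicyclic compounds (ring A C1–C5 and C10, ring B C5–C10, C17 on C8, C18 α-methyl and C19 β-carboxyl on C4, C20 on C10, chain C11–C16); the target is (13R)-13-hydroxylabd-8(17)-ene-15,19-dioic acid.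

Assumption: the lithio-enamine of D-valine tert-butyl ester is taken to methylate to the (1S)-keto ester (L-valine tert-butyl ester would be used if the sense is opposite), and pig liver esterase is taken to give the (S)-half ester.

**Diene (ring A)**

Step 1
Reactants: 1 tert-butyl 2-oxocyclohexane-1-carboxylate; 2 D-valine tert-butyl ester
Product: 3 tert-butyl (2R)-2-{[2-(tert-butoxycarbonyl)cyclohex-1-en-1-yl]amino}-3-methylbutanoate
Conditions: 4 Å MS, AcOH (cat.), PhMe, 60 °C
Reagents that add atoms: none
Why: Condensation of a β-keto ester with a primary amine (enamine formation) should give the hydrogen-bonded β-enamino ester that carries the chiral auxiliary.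

Step 2
Reactants: 3 enamino ester
Product: 6 tert-butyl (1S)-1-methyl-2-oxocyclohexane-1-carboxylate, via lithio-enamine 4 (not isolated), via methylated imine 5 (not isolated)
Conditions: LiN(i-Pr)2, PhMe, −78 °C; HMPA (1 equiv), MeI, −78 → −55 °C; then 10% aq. citric acid, rt
Reagents that add atoms: iodomethane, CI; water, O
Why: Auxiliary-controlled alkylation of a chiral lithio-enamine (aza-enolate alkylation) in which lithium is held by the nitrogen and both ester carbonyls, giving a chelate that, with HMPA bound to lithium, directs methyl iodide to the Re face to set C4, after which imine hydrolysis returns the auxiliary.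

Step 3
Reactants: 6 tert-butyl (1S)-1-methyl-2-oxocyclohexane-1-carboxylate
Product: 8 tert-butyl (1S)-1,3-dimethyl-2-oxocyclohexane-1-carboxylate (both C3 epimers), via lithium enolate 7 (not isolated)
Conditions: LiN(i-Pr)2, THF, −78 °C; MeI, −78 → −20 °C
Reagents that add atoms: iodomethane, CI
Why: Kinetic enolate alkylation at the only enolisable position brings in the future C20 methyl, and the configuration at this carbon is irrelevant because it becomes sp2 in the next step.

Step 4
Reactants: 8 tert-butyl (1S)-1,3-dimethyl-2-oxocyclohexane-1-carboxylate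
Product: 10 tert-butyl (1S)-1,3-dimethyl-2-(trifluoromethanesulfonyloxy)cyclohex-2-ene-1-carboxylate, via potassium enolate 9 (not isolated)
Conditions: KN(SiMe3)2, THF, −78 → 0 °C; PhNTf2, −78 → 0 °C
Reagents that add atoms: N-phenylbis(trifluoromethanesulfonimide), O=S(=O)(N(c1ccccc1)S(=O)(=O)C(F)(F)F)C(F)(F)F
Why: Enol triflate formation by deprotonation of the last α-hydrogen and O-sulfonylation should give the tetrasubstituted enol triflate without touching the quaternary centre.

Step 5
Reactants: 10 enol triflate
Product: 11 tert-butyl (1S)-2-ethenyl-1,3-dimethylcyclohex-2-ene-1-carboxylate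
Conditions: CH2=CHSnBu3, Pd(PPh3)4 (5 mol %), LiCl (3 equiv), THF, reflux
Reagents that add atoms: tributyl(vinyl)stannane, C=C[Sn](CCCC)(CCCC)CCCC
Why: Stille cross-coupling of an enol triflate with a vinylstannane, with chloride assisting transmetalation, is reliable for hindered cyclohexenyl triflates and gives the diene C10=C5–C6=C7.

**Ynone (C8, C9, C11–C17)**

Step 6
Reactants: 12 dimethyl 3-hydroxy-3-methylpentanedioate
Product: 13 (3S)-3-hydroxy-5-methoxy-3-methyl-5-oxopentanoic acid
Conditions: pig liver esterase, phosphate buffer pH 7.5 (pH-stat, 1 M NaOH), rt; then acidify to pH 2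
Reagents that add atoms: water, O
Why: Enzymatic desymmetrisation of a prochiral diester, in which the esterase hydrolyses one enantiotopic ester group, fixes the future C13 centre.

Step 7
Reactants: 13 (S)-half ester
Product: 14 1-tert-butyl 5-methyl (3R)-3-hydroxy-3-methylpentanedioate
Conditions: Cl3CC(=NH)O-t-Bu (2 equiv), CH2Cl2–cyclohexane, rt
Reagents that add atoms: tert-butyl 2,2,2-trichloroacetimidate, CC(C)(C)OC(=N)C(Cl)(Cl)Cl
Why: Imidate esterification, in which the acid itself activates the imidate, makes the two carboxyl termini chemically different while the tertiary alcohol stays free.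

Step 8
Reactants: 14 mixed diester
Product: 15 1-tert-butyl 5-methyl (3R)-3-methyl-3-(triethylsilyloxy)pentanedioate
Conditions: Et3SiOTf (1.3 equiv), 2,6-lutidine, CH2Cl2, −78 → −20 °C
Reagents that add atoms: triethylsilyl trifluoromethanesulfonate, CC[Si](CC)(CC)OS(=O)(=O)C(F)(F)F
Why: Silylation of a tertiary alcohol with a silyl triflate and a hindered base gives the ether that later blocks retro-aldol cleavage and oxa-conjugate addition of the β-oxy ketone.

Step 9
Reactants: 15 silyl ether diester
Product: 16 tert-butyl (3R)-5-[methoxy(methyl)amino]-3-methyl-5-oxo-3-(triethylsilyloxy)pentanoate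
Conditions: MeNH(OMe)·HCl (2 equiv), i-PrMgCl (4 equiv), THF, −20 → 0 °C
Reagents that add atoms: N,O-dimethylhydroxylamine hydrochloride, CNOC.Cl
Why: Aminolysis of the methyl ester by the chloromagnesium amide (Weinreb amide formation) should be selective because the tert-butyl ester is too hindered to react.

Step 10
Reactants: 16 Weinreb amide; 17 prop-1-yn-1-ylmagnesium bromide
Product: 19 tert-butyl (3R)-3-methyl-5-oxo-3-(triethylsilyloxy)oct-6-ynoate, via bromomagnesium hemiaminal 18 (not isolated)
Conditions: 17 (1.5 equiv), THF, −20 → 0 °C; sat. aq. NH4Cl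
Reagents that add atoms: none
Why: Weinreb ketone synthesis, in which the alkynyl Grignard adds once and the chelated adduct survives until work-up, gives the ynone while the tert-butyl ester is inert.

**Union and endgame**

Step 11
Reactants: 11 tert-butyl (1S)-2-ethenyl-1,3-dimethylcyclohex-2-ene-1-carboxylate (1.3 equiv); 19 ynone
Product: 20 di-tert-butyl (13R)-11-oxo-13-(triethylsilyloxy)labda-5,8-diene-15,19-dioate (10β-CH3, 4β-CO2t-Bu)
Conditions: Me2AlCl (1.5 equiv), CH2Cl2, −78 → −20 °C; aq. Rochelle salt
Reagents that add atoms: none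
Why: Complexation of the ynone carbonyl by Me2AlCl lowers its LUMO, and the diene C10=C5–C6=C7 adds in an asynchronous Diels–Alder reaction in which the unsubstituted terminus C7 bonds to the β-carbon C8 ahead of the bond from the tetrasubstituted terminus C10 to C9; the closest known reaction is the [4+2] cycloaddition of 2-methyl-1-vinylcyclohexenes with acetylenic esters and ketones. Ring B closes in this one event as a six-membered carbocycle (a cyclohexa-1,4-diene) by union of the four-carbon diene with the two-carbon alkyne. Regiochemistry follows from polarity (largest HOMO coefficient at C7, largest LUMO coefficient at C8), so the acyl group ends on C9 next to the quaternary carbon. The only new stereocentre, C10, is controlled by C4: the tert-butyl ester should prefer the pseudoaxial position of the ring A half-chair and the dienophile should add to the opposite (α) face, which places C20 cis to C19. The step needs face selectivity and enough reactivity at a hindered terminus, and these should come from the bulky ester, the low temperature that the Lewis acid allows and the sterically small linear alkyne; because both partners are single enantiomers the minor C10 epimer is a separable diastereomer. Without the Lewis acid, a β-methyl ynone would need temperatures at which the diene undergoes 1,5-hydrogen shift, and Me2AlCl also scavenges protons, so the silyl ether and both tert-butyl esters should persist.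

Step 12
Reactants: 20 Diels–Alder adduct
Product: 21 di-tert-butyl (13R)-11-oxo-13-(triethylsilyloxy)labd-8-ene-15,19-dioate (5α-H)
Conditions: H2 (1 atm), 10% Pd/C, EtOAc, rt
Reagents that add atoms: none
Why: Heterogeneous catalytic hydrogenation should saturate the trisubstituted C5=C6 bond from the α face, opposite the C20 methyl and the C19 ester, to give the trans ring fusion, while the tetrasubstituted hindered enone is left.

Step 13
Reactants: 21 conjugated enone
Product: 23 di-tert-butyl (13R)-11-oxo-13-(triethylsilyloxy)labd-8(17)-ene-15,19-dioate (9α-H), via photodienol 22 (not isolated)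
Conditions: hν (350 nm, Pyrex), 1,2-dimethylimidazole (0.2 equiv), MeCN, rt, Ar
Reagents that add atoms: none
Why: Photochemical deconjugation of an enone, in which excitation moves a C17 hydrogen to the carbonyl oxygen by a 1,5-hydrogen shift (possible because C11 and C17 are cis on C8=C9) and base-catalysed ketonisation of the dienol protonates C9 from the α face opposite C20, should give the equatorial side chain, which is also the thermodynamic epimer.

Step 14
Reactants: 23 β,γ-unsaturated ketone
Product: 24 di-tert-butyl (13R)-11-hydroxy-13-(triethylsilyloxy)labd-8(17)-ene-15,19-dioate (both C11 epimers)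
Conditions: NaBH4, MeOH–THF, −20 → 0 °C
Reagents that add atoms: none
Why: Hydride reduction of the ketone (either C11 epimer serves) should outrun base-induced reconjugation at low temperature, and the tert-butyl ester at C15 resists lactonisation by the C11 oxygen.

Step 15
Reactants: 24 C11 alcohol
Product: 25 di-tert-butyl (13R)-11-(phenoxythiocarbonyloxy)-13-(triethylsilyloxy)labd-8(17)-ene-15,19-dioate
Conditions: PhOC(S)Cl (2 equiv), pyridine, DMAP (cat.), CH2Cl2, rt
Reagents that add atoms: O-phenyl chlorothionoformate, S=C(Cl)Oc1ccccc1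
Why: Acylation with a thiocarbonyl chloride under nucleophilic catalysis gives the deoxygenation substrate without a strong base, so silyl migration from O13 to O11 is avoided.

Step 16
Reactants: 25 thionocarbonate
Product: 26 di-tert-butyl (13R)-13-(triethylsilyloxy)labd-8(17)-ene-15,19-dioate
Conditions: Bu3SnH (3 equiv, 0.3 M), AIBN (0.2 equiv), PhMe, 90 °C
Reagents that add atoms: none
Why: Barton–McCombie deoxygenation, in which the stannyl radical adds to sulfur and the released secondary C11 radical is reduced by the tin hydride, is run concentrated so that hydrogen transfer outruns 3-exo attack on the 8(17)-alkene.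

Step 17
Reactants: 26 protected labdene
Product: 28 (13R)-13-hydroxylabd-8(17)-ene-15,19-dioic acid (target), via bis(trimethylsilyl) ester 27 (not isolated)
Conditions: Me3SiOTf (6 equiv), 2,6-lutidine (8 equiv), CH2Cl2, 0 °C → rt; concentrate; Bu4NF (excess), THF, rt; aq. NaH2PO4 (pH 4)
Reagents that add atoms: none
Why: Silyl triflate-mediated cleavage of tert-butyl esters (loss of 2-methylpropene from the O-silylated ester, with no attack at the hindered C19 carbonyl) followed by fluoride desilylation of the silyl esters and the tertiary ether avoids the protic acid that would cyclise the 13-hydroxy-8(17)-ene to the 8,13-ether.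

**Compound list**

1 | tert-butyl 2-oxocyclohexane-1-carboxylate | O=C1CCCCC1C(=O)OC(C)(C)C | starting material
2 | D-valine tert-butyl ester, tert-butyl (2R)-2-amino-3-methylbutanoate | CC(C)[C@@H](N)C(=O)OC(C)(C)C | starting material
3 | tert-butyl (2R)-2-{[2-(tert-butoxycarbonyl)cyclohex-1-en-1-yl]amino}-3-methylbutanoate | CC(C)[C@@H](NC1=C(C(=O)OC(C)(C)C)CCCC1)C(=O)OC(C)(C)C | intermediate
4 | N-lithio derivative of 3 (lithio-enamine) | CC(C)[C@@H](N([Li])C1=C(C(=O)OC(C)(C)C)CCCC1)C(=O)OC(C)(C)C | intermediate (not isolated)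
5 | tert-butyl (1S)-2-{[(2R)-1-tert-butoxy-3-methyl-1-oxobutan-2-yl]imino}-1-methylcyclohexane-1-carboxylate | CC(C)[C@@H](N=C1CCCC[C@]1(C)C(=O)OC(C)(C)C)C(=O)OC(C)(C)C | intermediate (not isolated)
6 | tert-butyl (1S)-1-methyl-2-oxocyclohexane-1-carboxylate | O=C1CCCC[C@]1(C)C(=O)OC(C)(C)C | intermediate
7 | lithium enolate of 6 (C2=C3) | [Li]OC1=CCCC[C@]1(C)C(=O)OC(C)(C)C | intermediate (not isolated)
8 | tert-butyl (1S)-1,3-dimethyl-2-oxocyclohexane-1-carboxylate (C3 epimers) | CC1CCC[C@](C)(C(=O)OC(C)(C)C)C1=O | intermediate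
9 | potassium enolate of 8 (C2=C3) | [K]OC1=C(C)CCC[C@]1(C)C(=O)OC(C)(C)C | intermediate (not isolated)
10 | tert-butyl (1S)-1,3-dimethyl-2-(trifluoromethanesulfonyloxy)cyclohex-2-ene-1-carboxylate | O=S(=O)(OC1=C(C)CCC[C@]1(C)C(=O)OC(C)(C)C)C(F)(F)F | intermediate
11 | tert-butyl (1S)-2-ethenyl-1,3-dimethylcyclohex-2-ene-1-carboxylate | C=CC1=C(C)CCC[C@]1(C)C(=O)OC(C)(C)C | intermediate
12 | dimethyl 3-hydroxy-3-methylpentanedioate | COC(=O)CC(C)(O)CC(=O)OC | starting material
13 | (3S)-3-hydroxy-5-methoxy-3-methyl-5-oxopentanoic acid | COC(=O)C[C@@](C)(O)CC(=O)O | intermediate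
14 | 1-tert-butyl 5-methyl (3R)-3-hydroxy-3-methylpentanedioate | COC(=O)C[C@@](C)(O)CC(=O)OC(C)(C)C | intermediate
15 | 1-tert-butyl 5-methyl (3R)-3-methyl-3-(triethylsilyloxy)pentanedioate | COC(=O)C[C@@](C)(O[Si](CC)(CC)CC)CC(=O)OC(C)(C)C | intermediate
16 | tert-butyl (3R)-5-[methoxy(methyl)amino]-3-methyl-5-oxo-3-(triethylsilyloxy)pentanoate | CON(C)C(=O)C[C@@](C)(O[Si](CC)(CC)CC)CC(=O)OC(C)(C)C | intermediate
17 | prop-1-yn-1-ylmagnesium bromide | CC#C[Mg]Br | starting material
18 | bromomagnesium hemiaminal alkoxide from 16 and 17 | CC#CC(O[Mg]Br)(N(C)OC)C[C@@](C)(O[Si](CC)(CC)CC)CC(=O)OC(C)(C)C | intermediate (not isolated)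
19 | tert-butyl (3R)-3-methyl-5-oxo-3-(triethylsilyloxy)oct-6-ynoate | CC#CC(=O)C[C@@](C)(O[Si](CC)(CC)CC)CC(=O)OC(C)(C)C | intermediate
20 | di-tert-butyl (13R)-11-oxo-13-(triethylsilyloxy)labda-5,8-diene-15,19-dioate (10β-CH3, 4β-ester) | CC1=C(C(=O)C[C@@](C)(O[Si](CC)(CC)CC)CC(=O)OC(C)(C)C)[C@@]2(C)CCC[C@](C)(C(=O)OC(C)(C)C)C2=CC1 | intermediate
21 | di-tert-butyl (13R)-11-oxo-13-(triethylsilyloxy)labd-8-ene-15,19-dioate (5α-H) | CC1=C(C(=O)C[C@@](C)(O[Si](CC)(CC)CC)CC(=O)OC(C)(C)C)[C@@]2(C)CCC[C@](C)(C(=O)OC(C)(C)C)[C@@H]2CC1 | intermediate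
22 | di-tert-butyl (13R)-11-hydroxy-13-(triethylsilyloxy)labda-8(17),9(11)-diene-15,19-dioate (photodienol, OH cis to C8) | C=C1CC[C@@H]2[C@](C)(CCC[C@]2(C)C(=O)OC(C)(C)C)/C1=C(/O)C[C@@](C)(O[Si](CC)(CC)CC)CC(=O)OC(C)(C)C | intermediate (not isolated)
23 | di-tert-butyl (13R)-11-oxo-13-(triethylsilyloxy)labd-8(17)-ene-15,19-dioate (5α-H, 9α-H) | C=C1CC[C@@H]2[C@](C)(CCC[C@]2(C)C(=O)OC(C)(C)C)[C@H]1C(=O)C[C@@](C)(O[Si](CC)(CC)CC)CC(=O)OC(C)(C)C | intermediate
24 | di-tert-butyl (13R)-11-hydroxy-13-(triethylsilyloxy)labd-8(17)-ene-15,19-dioate (C11 epimers) | C=C1CC[C@@H]2[C@](C)(CCC[C@]2(C)C(=O)OC(C)(C)C)[C@H]1C(O)C[C@@](C)(O[Si](CC)(CC)CC)CC(=O)OC(C)(C)C | intermediate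
25 | di-tert-butyl (13R)-11-(phenoxythiocarbonyloxy)-13-(triethylsilyloxy)labd-8(17)-ene-15,19-dioate | C=C1CC[C@@H]2[C@](C)(CCC[C@]2(C)C(=O)OC(C)(C)C)[C@H]1C(OC(=S)Oc1ccccc1)C[C@@](C)(O[Si](CC)(CC)CC)CC(=O)OC(C)(C)C | intermediate
26 | di-tert-butyl (13R)-13-(triethylsilyloxy)labd-8(17)-ene-15,19-dioate | C=C1CC[C@@H]2[C@](C)(CCC[C@]2(C)C(=O)OC(C)(C)C)[C@H]1CC[C@@](C)(O[Si](CC)(CC)CC)CC(=O)OC(C)(C)C | intermediate
27 | bis(trimethylsilyl) (13R)-13-(triethylsilyloxy)labd-8(17)-ene-15,19-dioate | C=C1CC[C@@H]2[C@](C)(CCC[C@]2(C)C(=O)O[Si](C)(C)C)[C@H]1CC[C@@](C)(O[Si](CC)(CC)CC)CC(=O)O[Si](C)(C)C | intermediate (not isolated)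
28 | (13R)-13-hydroxylabd-8(17)-ene-15,19-dioic acid | C=C1CC[C@@H]2[C@](C)(CCC[C@]2(C)C(=O)O)[C@H]1CC[C@@](C)(O)CC(=O)O | target

**Step count and risks**

Total: 17 steps (diene 1–5, ynone 6–10, union 11, endgame 12–17). Longest linear sequence: 12 steps (1–5, then 11–17; the ynone branch 6–10, 11–17 is equally long).

Step 11. The cycloaddition may be too slow at the tetrasubstituted terminus, may close stepwise to a cyclobutene instead of ring B, or may discriminate poorly between the two faces at C10. The fallback uses a more reactive, sterically smaller dienophile and sets out from Weinreb amide 16 and diene 11. Amide 16 is treated with propargylmagnesium bromide (Et2O, −78 °C) to give the propargyl ketone tert-butyl (3R)-3-methyl-5-oxo-3-(triethylsilyloxy)oct-7-ynoate F1. Et3N (CH2Cl2, rt) isomerises it to the allenyl ketone tert-butyl (3R)-3-methyl-5-oxo-3-(triethylsilyloxy)octa-6,7-dienoate F2. Its α,β-double bond adds to 11 with the same regiochemistry (C7–C8 and C9–C10; PhMe, 80 °C, or Me2AlCl at low temperature) to give di-tert-butyl (13R)-11-oxo-13-(triethylsilyloxy)labda-5,8(17)-diene-15,19-dioate F3 as C9 epimers. Mild base (Et3N or DBU, CH2Cl2, rt) then moves the exocyclic double bond into conjugation, and the route is rejoined at 20.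

Step 13. The photodienol may revert to the conjugated enone faster than it is protonated at C9, or the β,γ-unsaturated ketone may be consumed by secondary photoreactions (acyl shift, hydrogen abstraction by the excited carbonyl). The fallback replaces light by a silicon-directed deconjugation and sets out from 16 and 11. Amide 16 is treated with the lithium acetylide of 3-(trimethylsilyl)propyne (n-BuLi, THF, −78 °C) to give tert-butyl (3R)-3-methyl-5-oxo-3-(triethylsilyloxy)-8-(trimethylsilyl)oct-6-ynoate F4. Cycloaddition with 11 as in step 11 gives di-tert-butyl (13R)-11-oxo-13-(triethylsilyloxy)-17-(trimethylsilyl)labda-5,8-diene-15,19-dioate F5. Hydrogenation as in step 12 gives di-tert-butyl (13R)-11-oxo-13-(triethylsilyloxy)-17-(trimethylsilyl)labd-8-ene-15,19-dioate F6. Buffered fluoride (Bu4NF/AcOH, THF, −20 °C) removes the allylic silyl group as a dienolate that is protonated at C9 from the α face, and the route is rejoined at 23.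

Step 16. The secondary C11 radical may cyclise onto the 8(17)-alkene and reopen with migration of C8 from C9 to C11 (enlargement of ring B) before it is reduced, or the thionocarbonate may undergo thermal syn-elimination. The fallback removes the oxygen through a hydrazone and sets out from ketone 23, bypassing 24 and 25. TsNHNH2 (MeOH, 40 °C) gives the tosylhydrazone di-tert-butyl (13R)-11-(4-methylbenzenesulfonylhydrazono)-13-(triethylsilyloxy)labd-8(17)-ene-15,19-dioate F7. Reduction with catecholborane (CHCl3, 0 °C) and then NaOAc·3H2O (60 °C) eliminates sulfinate and releases N2 from the diazene, and the route is rejoined at 26.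

**Further compounds**

F1 | step 11 | tert-butyl (3R)-3-methyl-5-oxo-3-(triethylsilyloxy)oct-7-ynoate | C#CCC(=O)C[C@@](C)(O[Si](CC)(CC)CC)CC(=O)OC(C)(C)C
F2 | step 11 | tert-butyl (3R)-3-methyl-5-oxo-3-(triethylsilyloxy)octa-6,7-dienoate | C=C=CC(=O)C[C@@](C)(O[Si](CC)(CC)CC)CC(=O)OC(C)(C)C
F3 | step 11 | di-tert-butyl (13R)-11-oxo-13-(triethylsilyloxy)labda-5,8(17)-diene-15,19-dioate (C9 epimers) | C=C1CC=C2[C@](C)(CCC[C@]2(C)C(=O)OC(C)(C)C)C1C(=O)C[C@@](C)(O[Si](CC)(CC)CC)CC(=O)OC(C)(C)C
F4 | step 13 | tert-butyl (3R)-3-methyl-5-oxo-3-(triethylsilyloxy)-8-(trimethylsilyl)oct-6-ynoate | C[Si](C)(C)CC#CC(=O)C[C@@](C)(O[Si](CC)(CC)CC)CC(=O)OC(C)(C)C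
F5 | step 13 | di-tert-butyl (13R)-11-oxo-13-(triethylsilyloxy)-17-(trimethylsilyl)labda-5,8-diene-15,19-dioate | C[Si](C)(C)CC1=C(C(=O)C[C@@](C)(O[Si](CC)(CC)CC)CC(=O)OC(C)(C)C)[C@@]2(C)CCC[C@](C)(C(=O)OC(C)(C)C)C2=CC1
F6 | step 13 | di-tert-butyl (13R)-11-oxo-13-(triethylsilyloxy)-17-(trimethylsilyl)labd-8-ene-15,19-dioate (5α-H) | C[Si](C)(C)CC1=C(C(=O)C[C@@](C)(O[Si](CC)(CC)CC)CC(=O)OC(C)(C)C)[C@@]2(C)CCC[C@](C)(C(=O)OC(C)(C)C)[C@@H]2CC1
F7 | step 16 | di-tert-butyl (13R)-11-(4-methylbenzenesulfonylhydrazono)-13-(triethylsilyloxy)labd-8(17)-ene-15,19-dioate | C=C1CC[C@@H]2[C@](C)(CCC[C@]2(C)C(=O)OC(C)(C)C)[C@H]1C(=NNS(=O)(=O)c1ccc(C)cc1)C[C@@](C)(O[Si](CC)(CC)CC)CC(=O)OC(C)(C)C
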